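A rise of Q as even as the one in the west run invites counting first-order half-lives, but by the steps under discussion each Q takes a D as well as an E, so the rate falls with [D] and [E] at once.

all flasks: X 0.10 M
- west: D 1.1 equiv; the very flask that is asked about, followed so far
- flask: D 1.10 equiv; time 1.5 h

west run (percent of the X charged)

| time / min | Q / % | G / % |
|---|---|---|
| 2.00 | 5 | 10 |
| 6.00 | 13 | 13 |
| 10.0 | 22 | 11 |
| 15.0 | 30 | 15 |

(standard deviation of a reading: 2 percentage points)

- ratio of Q to G at 20 s
- ratio of Q to G at 5.0 min
- ratio of Q to G at 1.5 h
- which of Q and G there is more of at 1.5 h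

We count turnovers instead, treating E and D as partners in second-order decay. With equal stocks of E and D, after N turnovers a share N/(1+N) of either has become Q, and we take the two stocks of the flask asked about as equal. Each G takes two D, so the D stock for Q is the charge less two G.

The charge stands in the recipe, so the doubt lies in the readings. Taking the G plateau at 11 % gives a final ratio of 6.05, and taking it at 15 % gives 4.17. Taking the turnover time from the Q reading at 6.00 min gives 4.74. So the plateau is the number to know well, and we average its last readings.

G plateau: 13.0 %

D stock for Q: 84.0 %, beside an E stock of 87.0 %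

Turnover time, after which as much stock has become Q as is left: 27.0 min

Q at 1.5 h: 64.6 %, a ratio of 4.97, so we expect more Q than G

At 5.0 min we reckon a ratio of 1.01. The time 20 s lies before the first reading, and we commit to no figure for it.

The forecast gave 0.15, 0.93 and 6 for the ratios at the asked times, in order, with Q ahead, allowing that “D runs low and may slow Q slightly”.

The flask gives 0.197, 1.15 and 5.12, with 67.6 % of Q against 13.2 % of G at 1.5 h.

    X → Z (k = 0.100 s⁻¹)
    X + D → J (k = 0.152 M⁻¹ s⁻¹)
    D + E ⇌ L (K = 1.90 M⁻¹, k = 0.144 M⁻¹ s⁻¹)
    D + J → G (k = 0.103 M⁻¹ s⁻¹)
    Z → E (k = 0.452 s⁻¹)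
    L → Q (k = 0.00527 s⁻¹)

The neighbour charged with 0.660 equiv of D ends with 8.33 % of G, so its D stock for Q is 49.3 % beside 91.7 % of E. With stocks this unequal, the turnover count takes its other form: the ratio of E left to D left grows exponentially, and the exponent is the neighbour's excess of E over D, in units of the D stock of the flask asked about, times time over the turnover time. Over 1.5 h that factor is 5.37, which leaves 44.6 % of Q. The neighbour holds 45.7 % of Q at 1.50 h, a ratio to G of 5.49.

(Readings and results are simulated from invented constants.)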